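**Retrosynthetic overview**

1. Numbering: ring A is the 1,3,5-trisubstituted ring (OH at C1, ether O at C3, bridge at C5); ring B carries the ether O at C1, OH at C2 and C6 and the bridge at C4; the bridge carbons run from C1' (on ring B) to C14' (on ring A).
2. Robustol ⇐ O-demethylation ⇐ hydrogenation of a 22-membered macrocyclic diene (C1'=C2' and C13'=C14').
3. Key disconnection: this diene ⇒ a diaryl ether with a vinyl group on ring A (C14') and an (E)-propenyl group on ring B (C1') plus cyclododecene (C2'–C13'), joined in one ring-opening/ring-closing metathesis cascade in which the macrocycle closes at C1'=C2'.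
4. Enabling feature: the C1'–C14' bridge is fourteen unbranched, unsubstituted CH2 groups with both end carbons benzylic, so C2'–C13' map atom for atom onto cyclododecene and C1' and C14' onto aryl-olefin carbons; the meta (ring A)/para (ring B) diaryl ether cannot close its two olefins on each other (10-membered ring) but gives a strain-free 22-membered ring once the C12 unit is inserted.
5. Diaryl ether: Ullmann coupling of (E)-4-propenyl-2,6-dimethoxyphenol with 3-bromo-5-methoxybenzaldehyde, then Wittig methylenation; rings A and B are bought as arenes, so the only ring formed is the 22-membered macrocycle (step 3).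

Key step: step 3

Remark: cyclododecene is used as the commercial cis/trans mixture and the macrocyclic diene is carried on as an E/Z mixture; neither matters because step 4 saturates every C=C bond.

**Route**

Step 1
Reactants: 1 (E)-2,6-dimethoxy-4-(prop-1-en-1-yl)phenol; 2 3-bromo-5-methoxybenzaldehyde
Product: 3 3-{2,6-dimethoxy-4-[(E)-prop-1-en-1-yl]phenoxy}-5-methoxybenzaldehyde
Conditions: CuI (10 mol%), picolinic acid (20 mol%), K3PO4 (2 equiv), degassed DMSO, 90 °C
Reagents that add atoms: none
Why: Ullmann-type diaryl ether synthesis, in which the electron-rich phenoxide of 1 couples with the unhindered aryl bromide 2 on ligated monovalent copper; the two ortho-methoxy groups are small enough for the ligand-accelerated coupling, the aldehyde is inert to phosphate base, and degassing protects the oxidation-prone propenylphenoxide.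

Step 2
Reactants: 3 3-{2,6-dimethoxy-4-[(E)-prop-1-en-1-yl]phenoxy}-5-methoxybenzaldehyde
Product: 4 2-(3-ethenyl-5-methoxyphenoxy)-1,3-dimethoxy-5-[(E)-prop-1-en-1-yl]benzene
Conditions: Ph3PCH3Br, KOtBu, THF, 0 °C to rt
Reagents that add atoms: methyltriphenylphosphonium bromide, C[P+](c1ccccc1)(c1ccccc1)c1ccccc1.[Br-]
Why: Wittig methylenation of an aryl aldehyde with the non-stabilized ylide should be fast and leaves the diaryl ether and the propenyl group untouched.

Step 3
Reactants: 4 2-(3-ethenyl-5-methoxyphenoxy)-1,3-dimethoxy-5-[(E)-prop-1-en-1-yl]benzene; 5 cyclododecene
Product: 7 tri-O-methyl-1',2',13',14'-tetradehydrorobustol (22-membered macrocyclic diene as E/Z mixture), via ring-opened cross-metathesis triene 6 (not isolated)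
Conditions: 5 (2 equiv), second-generation Grubbs catalyst (H2IMes)(PCy3)Cl2Ru=CHPh (5 mol%, two portions), 1,4-benzoquinone (10 mol%), CH2Cl2 (3 mM in 4), 40 °C, argon sweep
Reagents that add atoms: none
Why: Proposed new method: the ruthenium carbene loads first onto the terminal vinyl group of ring A (the fastest olefin present; the 1,2-disubstituted propenyl group of ring B and the internal olefin of 5 react more slowly), the resulting benzylidene ring-opens 5 through a ruthenacyclobutane, and the tethered C12 alkylidene (free as triene 6 after carbene hand-over to another vinyl group) then undergoes [2+2] cycloaddition/cycloreversion with the propenyl C=C of ring B, which forms the C1'=C2' bond at the ring B benzylic carbon, closes the macrocycle and expels Ru=CHCH3, which leaves as propene when it reloads onto the next vinyl group. The closest known reaction type is ring-expansion metathesis, in which an acyclic diene with acrylate-type ends and a cycloalkene give a macrocycle by the same ring-opening/cross/ring-closing sequence, together with ring-opening cross-metathesis of cycloalkenes with styrenes and macrocyclic ring-closing metathesis of styrenyl olefins; new is the use of a diaryl ether with two different aryl olefins as the diene. One ring closes, the 22-membered meta,para-cyclophane, by ring-closing metathesis at the ring B end. No stereocentre is formed and the E/Z composition at both C=C bonds is without consequence because step 4 saturates them. The step needs 1:1 uptake of 5 and cyclization instead of oligomerization: the two aryl olefins of 4 cannot close on each other (a 10-membered ring through a para-phenylene), so cyclization is possible only after insertion of the C12 unit, high dilution disfavours intermolecular stilbene-type coupling, and since every exchange is reversible while propene is swept out, doubly inserted rings and open-chain oligomers should be funnelled by backbiting to the strain-free 1:1 macrocycle. The vinyl/propenyl difference orders the events so that ring A opens the cascade and ring B closes it; should a minor part of the material react in the reverse order, it converges on the same compound 7.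

Step 4
Reactants: 7 tri-O-methyl-1',2',13',14'-tetradehydrorobustol
Product: 8 tri-O-methylrobustol
Conditions: H2 (1 atm), 10% Pd/C, EtOAc, rt
Reagents that add atoms: none
Why: Heterogeneous catalytic hydrogenation should saturate both 1,2-disubstituted styrenyl C=C bonds without touching the aryl methyl ethers or the diaryl ether, and it erases the E/Z mixture.

Step 5
Reactants: 8 tri-O-methylrobustol
Product: 10 robustol, via tris(dibromoboryl) ether 9 (not isolated)
Conditions: BBr3 (6 equiv), CH2Cl2, −78 °C to rt; then ice/H2O
Reagents that add atoms: boron tribromide, BrB(Br)Br (its boron and bromine atoms stay only in intermediate 9 and are lost on hydrolysis)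
Why: Lewis acid ether cleavage, in which BBr3 coordinates each methoxy oxygen and bromide removes the methyl group by SN2; the diaryl ether C–O bonds are inert because neither aryl carbon can undergo substitution, and aqueous work-up hydrolyses the aryl borates of 9 to the triol.

**Compound list**

1 | (E)-2,6-dimethoxy-4-(prop-1-en-1-yl)phenol | C/C=C/c1cc(OC)c(O)c(OC)c1 | starting material
2 | 3-bromo-5-methoxybenzaldehyde | O=Cc1cc(Br)cc(OC)c1 | starting material
3 | 3-{2,6-dimethoxy-4-[(E)-prop-1-en-1-yl]phenoxy}-5-methoxybenzaldehyde | O=Cc1cc(OC)cc(Oc2c(OC)cc(/C=C/C)cc2OC)c1 | intermediate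
4 | 2-(3-ethenyl-5-methoxyphenoxy)-1,3-dimethoxy-5-[(E)-prop-1-en-1-yl]benzene | C=Cc1cc(OC)cc(Oc2c(OC)cc(/C=C/C)cc2OC)c1 | intermediate
5 | cyclododecene (cis/trans mixture) | C1=CCCCCCCCCCC1 | starting material
6 | 2-[3-methoxy-5-(tetradeca-1,13-dien-1-yl)phenoxy]-1,3-dimethoxy-5-[(E)-prop-1-en-1-yl]benzene (E/Z at the new styrenyl C=C) | C=CCCCCCCCCCCC=Cc1cc(OC)cc(Oc2c(OC)cc(/C=C/C)cc2OC)c1 | intermediate
7 | tri-O-methyl-1',2',13',14'-tetradehydrorobustol: 22-membered ring, ring A C5–CH=CH–(CH2)10–CH=CH–C4 ring B, ring A C3–O–C1 ring B, OMe at C1 of ring A and at C2 and C6 of ring B (E/Z mixture at both C=C) | COc1cc2cc(c1)Oc1c(OC)cc(cc1OC)C=CCCCCCCCCCCC=C2 | intermediate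
8 | tri-O-methylrobustol (saturated (CH2)14 bridge) | COc1cc2cc(c1)Oc1c(OC)cc(cc1OC)CCCCCCCCCCCCCC2 | intermediate
9 | robustol tris(O-dibromoboryl) ether | BrB(Br)Oc1cc2cc(c1)Oc1c(OB(Br)Br)cc(cc1OB(Br)Br)CCCCCCCCCCCCCC2 | intermediate
10 | robustol: ring A C5 and ring B C4 joined by (CH2)14, ring A C3 and ring B C1 joined by O, OH at C1 of ring A and at C2 and C6 of ring B | Oc1cc2cc(c1)Oc1c(O)cc(cc1O)CCCCCCCCCCCCCC2 | target

**Step count and risks**

Total step count: 5. Longest linear sequence: 5 steps (from 1 or 2 to 10).

Steps most likely to fail:

Step 3 (bears the label). What may go wrong: intermolecular cross-metathesis between aryl olefins of different molecules, giving stilbene-type oligomers that re-enter the equilibrium only slowly, and multiple insertion of cyclododecene may outrun the 1:1 ring closure. The fallback uses known chemistry only, sets out from 4 and comes back at 8. The vinyl group of 4 is hydroborated selectively with 9-BBN (9-borabicyclo[3.3.1]nonane), the terminal styrene reacting far faster than the 1,2-disubstituted propenyl group, to give the alkylborane F1. F1 is coupled in the same flask with 12-bromododec-1-ene by an alkyl–alkyl Suzuki–Miyaura reaction (Pd(OAc)2, PCy3, K3PO4·H2O, THF, rt) to give the tetradec-13-enyl arene F2. Conventional ring-closing metathesis of F2 at high dilution with the second-generation Grubbs catalyst (H2IMes)(PCy3)Cl2Ru=CHPh joins the terminal olefin to the propenyl carbon of ring B with loss of propene and should give the macrocyclic monoene F3. Hydrogenation of F3 under the conditions of step 4 gives 8. The ring is still closed at the same benzylic C=C bond on ring B.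

Step 1. What may go wrong: slow coupling of the doubly ortho-substituted phenoxide, so that one-electron oxidation of the 4-propenylphenoxide to dimers by adventitious divalent copper and oxygen takes over. The fallback is a metal-free O-arylation with a diaryliodonium salt; it sets out from 2 and 1 and comes back at 3. 2 is converted by a copper-catalysed aromatic Finkelstein exchange (CuI, NaI, trans-N,N'-dimethylcyclohexane-1,2-diamine, dioxane, 110 °C) into 3-iodo-5-methoxybenzaldehyde F4. F4 is oxidized (mCPBA, TsOH·H2O, MeCN) and trapped with 1,3,5-trimethoxybenzene to give (3-formyl-5-methoxyphenyl)(2,4,6-trimethoxyphenyl)iodonium tosylate F5. The phenoxide of 1 (K2CO3, toluene, rt to 50 °C) then attacks the iodine, and reductive ligand coupling transfers the less electron-rich formyl-bearing aryl group, which should give 3 beside 2-iodo-1,3,5-trimethoxybenzene. This runs near room temperature without a redox-active metal and is insensitive to ortho substituents on the phenol.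

Step 5. What may go wrong: incomplete cleavage of the two methoxy groups that flank the diaryl ether oxygen on ring B, or degradation of the electron-rich triol on long exposure to the Lewis acid. The fallback sets out from 8 and comes back at 10: nucleophilic demethylation by SN2 attack of ethanethiolate on the methyl carbons (NaSEt, DMF, 140 °C, then acidic work-up), a basic process that forms ethyl methyl sulfide and leaves the diaryl ether untouched.

**Further compounds**

F1 | step 3 | 9-{2-[3-(2,6-dimethoxy-4-[(E)-prop-1-en-1-yl]phenoxy)-5-methoxyphenyl]ethyl}-9-borabicyclo[3.3.1]nonane | COc1cc(CCB2C3CCCC2CCC3)cc(Oc2c(OC)cc(/C=C/C)cc2OC)c1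
F2 | step 3 | 2-[3-methoxy-5-(tetradec-13-en-1-yl)phenoxy]-1,3-dimethoxy-5-[(E)-prop-1-en-1-yl]benzene | C=CCCCCCCCCCCCCc1cc(OC)cc(Oc2c(OC)cc(/C=C/C)cc2OC)c1
F3 | step 3 | tri-O-methyl-1',2'-didehydrorobustol (macrocyclic monoene, E/Z) | COc1cc2cc(c1)Oc1c(OC)cc(cc1OC)C=CCCCCCCCCCCCC2
F4 | step 1 | 3-iodo-5-methoxybenzaldehyde | O=Cc1cc(I)cc(OC)c1
F5 | step 1 | (3-formyl-5-methoxyphenyl)(2,4,6-trimethoxyphenyl)iodonium 4-methylbenzenesulfonate | O=Cc1cc(OC)cc([I+]c2c(OC)cc(OC)cc2OC)c1.Cc1ccc(cc1)S([O-])(=O)=O
F0 | step 5 | none | none
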